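The earlier runs and the new flask come from a simulation from invented constants; the scatter is artificial.

What is left of the starting material, as a fraction of the charge, is the number to follow in flasks theta and epsilon.

| flask | starting material | remark | time |
|---|---|---|---|
| winter | 0.70 M | run made earlier |  |
| summer | 1.1 M | run made earlier |  |
| theta | 0.50 M |  | 40 min |
| epsilon | 0.50 M |  | 50 min |

| run | time / min | starting material / % | target / % | isomer of the product / % |
|---|---|---|---|---|
| winter | 6.00 | 93.2 | 5.5 | 2.0 |
| winter | 12.0 | 87.3 | 9.3 | 4.0 |
| winter | 20.0 | 80.3 | 14.4 | 5.1 |
| winter | 25.0 | 77.3 | 18.2 | 4.9 |
| summer | 6.00 | 92.8 | 5.4 | 1.7 |
| summer | 12.0 | 87.0 | 9.7 | 3.1 |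
| summer | 20.0 | 80.1 | 16.4 | 3.6 |
| summer | 25.0 | 75.4 | 20.3 | 4.1 |

(each reading ± 0.3 percentage points)

- what is said of target includes crystals
- crystals is a solid; its amount is given per volume of the solution
- the analysis behind the earlier runs scatters by 0.3 percentage points, standard deviation
- what may be going on: isomer of the product <-> starting material; crystals <-> target; starting material <-> target; target <-> isomer of the product

* which of these there is most of at the end, counted by the starting material in it, theta (isomer of the product / starting material / target)
* which of these there is most of at the end, counted by the starting material in it, epsilon (isomer of the product / starting material / target)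
* the largest of these amounts at the end, in percent of the starting material charged, theta
* the largest of these amounts at the end, in percent of the starting material charged, epsilon

Does the balance close? At the last readings, the fractions of starting material, target (crystals included) and isomer of the product sum to 100% in the winter run and 99.8% in the summer run. Starting material therefore leads once its leftover exceeds the other two together.

What do you carry forward? The last winter reading gives 0.0103 min⁻¹ for the leftover constant, an apparent first-order rate constant: minus the natural logarithm of the leftover fraction, divided by the time. I take the winter run because its charge lies nearer; the summer run gives 0.0113 min⁻¹.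

Your answer? I reckon a leftover of 66.2% in theta and 59.8% in epsilon. The leftover equals the other two together at 67.3 min, later than either reading, so starting material is the largest in both.

But is the constant constant? No. The first winter reading gives 0.0117 min⁻¹, more than the last, and the first summer reading gives 0.0125 min⁻¹, also more than its last. The loss slows in both runs, so I hold my two figures as low sides.

The forecast names starting material at 65% for theta and starting material at 59% for epsilon, on the ground “the rate does not depend on concentration”. My figures lie above its figures .

Theta gives starting material at 68.2%, the largest, and epsilon gives starting material at 62.9%, the largest. The forecast's choices are right and its values lie within the tolerance.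

    isomer of the product ⇌ starting material (k = 2.10 × 10⁻⁴ s⁻¹)
    crystals ⇌ target, rate k2*(cs2 - [target]) while solid is left; crystals form when [target] > cs2 (solubility = 43.0 mM, k = 0.00770 s⁻¹)
    starting material ⇌ target (K = 0.410, k = 1.70 × 10⁻⁴ s⁻¹)
    target ⇌ isomer of the product (K = 0.530, k = 0.00130 s⁻¹)

Theta's own leftover constant is 0.00957 min⁻¹, smaller than the winter value. Now take the neighbouring flask, the same as theta but read at 2.5 h. Theta's constant predicts a leftover of 23.8%, but the neighbouring flask holds 33.8%, a constant of 0.00723 min⁻¹. Read that late, starting material no longer leads: target stands at 61.2% of the charge.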